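## Retrosynthetic overview

1. Target ⇒ 3-oxo-1-ene 19,20-lactone: C2–OH by exo-face enolate oxygenation and C3–OH by equatorial hydride delivery, both in the last step.
2. ⇒ 3β-hydroxy-1-ene 19,20-lactone ⇒ key C10–C20 bond by a [2,3]-Wittig–Still shift of a 2α-O–CH2Li ether. The α-alkoxymethyllithium is a reversed-polarity hydroxymethyl anion; C10 is the normally electrophilic allylic terminus. The shift sets the C10 quaternary centre and feeds the lactonisation.
3. ⇒ 2α-hydroxy-1(10)-ene 19-carboxylate ⇐ saponification of the 19,2-lactone of the iso-gibberellic acid series ⇐ base-induced lactone transposition of gibberellic acid 1; the 13-OH is removed by oxalate radical deoxygenation.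
4. Ring order: carbocycles A, B, C, D and their ring-fusion stereocentres come intact from 1; the γ-lactone is moved (10→2), then opened; the only ring built is the δ-lactone (C19–O–C20), closed in the key step.

Assumption: gibberellic acid 1 (GA3), a bulk fermentation product sold as a plant-growth regulator, is taken as the cheap commercial starting material, so the route is a chiral-pool (relay) synthesis; α/β and C-numbers follow the usual gibberellin drawing (C19, C20 and the lactone bridge α; H-5, H-9 and C18 β).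

## Route

Step 1
Reactants: 1 gibberellic acid (GA3)
Product: 3 iso-gibberellic acid (3β,13-dihydroxy-1(10),16-diene 19,2α-lactone 7-acid), via disodium epoxy-dicarboxylate 2 (not isolated)
Conditions: 0.1 M aq. NaOH (2.2 equiv), 20 °C, 2 h; then 1 M HCl to pH 3, 0 °C
Reagents that add atoms: none
Why: Base-induced allylic lactone transposition known for GA3: the ionised 3β-hydroxyl displaces the C10 carboxylate in an antiperiplanar SN2′ reaction to give vinyl epoxide 2, which the C19 carboxylate re-opens at C2 from the α face (SN2), so C3 stays β, the new C2–O bond is α and the 1(10)-alkene needed for the key step is in place.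

Step 2
Reactants: 3 iso-gibberellic acid
Product: 5 3-O-(tetrahydropyran-2-yl)-iso-gibberellic acid, via THP ester 4 (not isolated)
Conditions: DHP (3 equiv), PPTS (0.1 equiv), CH2Cl2/THF, 0 °C → rt; then AcOH/THF/H2O (1:4:1), rt, 30 min
Reagents that add atoms: 3,4-dihydro-2H-pyran C1=COCCC1
Why: Acid-catalysed acetalisation (THP protection) takes the secondary 3β-OH and the carboxyl group but not the hindered bridgehead tertiary 13-OH, and the acylal-type THP ester is hydrolysed by aqueous acetic acid at room temperature far faster than the THP ether; no skeletal stereocentre is touched and the acetal carbon is an inconsequential epimer mixture.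

Step 3
Reactants: 5 3-O-THP-iso-gibberellic acid
Product: 7 13-O-(methoxyoxalyl)-3-O-THP-iso-gibberellic acid, via mixed anhydride 6 (not isolated)
Conditions: ClCOCO2Me (3 equiv), pyridine (6 equiv), DMAP (0.2 equiv), CH2Cl2, 0 °C → rt; then H2O, 0 °C, 15 min
Reagents that add atoms: methyl chlorooxoacetate COC(=O)C(=O)Cl
Why: DMAP-catalysed acylation of the only free hydroxyl (tertiary C13–OH) installs the methyl oxalate needed for radical deoxygenation, while the C7 acid is carried transiently as a mixed oxalic anhydride that water cleaves at the oxalyl carbonyl during the quench.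

Step 4
Reactants: 7 13-O-(methoxyoxalyl)-3-O-THP-iso-gibberellic acid
Product: 8 13-deoxy-3-O-THP-iso-lactone acid (3β-THP-oxy-1(10),16-diene 19,2α-lactone 7-acid)
Conditions: Bu3SnH (2.5 equiv), AIBN (0.2 equiv), Et3N (1.2 equiv), toluene, 100 °C
Reagents that add atoms: none
Why: Radical deoxygenation of a tertiary methyl oxalate (Barton–McCombie-type chain) gives the bridgehead C13 radical, which cannot delocalise into the 16-ene (anti-Bredt) and is reduced by Bu3SnH to the only possible 13-H configuration, Et3N buffering the C7 acid so that the THP ether survives.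

Step 5
Reactants: 8 13-deoxy-3-O-THP-iso-lactone acid; 9 tributyl(iodomethyl)stannane
Product: 11 2α-[(tributylstannyl)methoxy]-3β-THP-oxy-1(10),16-diene-7,19-dioic acid, via dipotassium hydroxy-dicarboxylate 10 (not isolated)
Conditions: KOH (2.1 equiv), dioxane/H2O, 60 °C; evaporate, toluene azeotrope; KH (1.3 equiv), 18-crown-6, THF/DMF, 0 °C; 9 (1.3 equiv), 0 °C → rt; then cold aq. KHSO4
Reagents that add atoms: tributyl(iodomethyl)stannane 9 CCCC[Sn](CCCC)(CCCC)CI; potassium hydroxide [K+].[OH-]
Why: Saponification of the γ-lactone by acyl–oxygen cleavage frees the allylic 2α-OH with C2 unchanged, and Williamson etherification of its potassium alkoxide with the α-stannyl iodide outpaces alkylation of the two hindered carboxylates, the 3β-oxygen being blocked as a THP acetal that cannot migrate.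

Step 6
Reactants: 11 2α-[(tributylstannyl)methoxy] diacid
Product: 14 3β-hydroxygibberella-1,16-diene-7,19-dioic acid 19,20-lactone, via lithiomethyl ether 12 (not isolated), via trilithium C20-alkoxide 13 (not isolated)
Conditions: n-BuLi (3.5 equiv), THF, −78 → −20 °C; then AcOH/THF/H2O (3:1:1), 45 °C
Reagents that add atoms: none
Why: Tin–lithium exchange on the dilithium dicarboxylate gives an α-alkoxymethyllithium (a reversed-polarity hydroxymethyl anion) that undergoes the suprafacial [2,3]-sigmatropic Wittig–Still rearrangement from the pseudoaxial 2α-oxygen to C10, so the C10–C20 bond and the quaternary centre form on the α face (trans to H-5β and H-9β) with the alkene moving to C1=C2, after which aqueous acetic acid closes the 1,3-diaxial C20–OH/C19–CO2H pair to the δ-lactone and removes the THP group.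

Step 7
Reactants: 14 3β-hydroxy-1-ene 19,20-lactone acid
Product: 15 3-oxogibberella-1,16-diene-7,19-dioic acid 19,20-lactone
Conditions: MnO2 (20 equiv), acetone, rt
Reagents that add atoms: none
Why: Chemoselective allylic alcohol oxidation with MnO2 converts the pseudoaxial 3β-OH into the 1-en-3-one without touching the isolated 16-ene, the lactone or the acid; C3 is flattened on purpose because C2 and C3 are both set in step 8.

Step 8
Reactants: 15 3-oxo-1-ene 19,20-lactone acid
Product: 18 2β,3β-dihydroxygibberell-16-ene-7,19-dioic acid 19,20-lactone (target), via dipotassium enolate 16 (not isolated), via dipotassium ketol salt 17 (not isolated)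
Conditions: K[BH(s-Bu)3] (2.2 equiv), THF, −78 °C; 2-(phenylsulfonyl)-3-phenyloxaziridine (1.3 equiv), −78 °C; K[BH(s-Bu)3] (3 equiv), −78 °C; AcOH
Reagents that add atoms: 2-(phenylsulfonyl)-3-phenyloxaziridine (Davis oxaziridine) O=S(=O)(N1OC1c1ccccc1)c1ccccc1
Why: Conjugate hydride reduction of the β-unsubstituted enone gives the potassium enolate, Davis enolate hydroxylation then occurs at C2 from the exo β face because the α face is capped by the C19–O–C20 bridge, and the bulky borohydride finally reduces the 3-ketone by equatorial approach to the axial 3β-alcohol (as with 3-oxo-gibberellins), giving the cis-2β,3β-diol.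

## Compound list

1 | gibberellic acid (GA3; 3β,13-dihydroxy-20-norgibberella-1,16-diene-7,19-dioic acid 19,10α-lactone) | C=C1C[C@]23C[C@@]1(O)CC[C@H]2[C@@]12C=C[C@H](O)[C@@](C)(C(=O)O1)[C@H]2[C@@H]3C(=O)O | starting material
2 | disodium 2β,3β-epoxy-13-hydroxy-20-norgibberella-1(10),16-diene-7,19-dioate (not isolated) | C=C1C[C@]23C[C@@]1(O)CC[C@H]2C1=C[C@@H]4O[C@@H]4[C@@](C)(C(=O)[O-])[C@H]1[C@@H]3C(=O)[O-].[Na+].[Na+] | intermediate
3 | iso-gibberellic acid (3β,13-dihydroxy-20-norgibberella-1(10),16-diene-7,19-dioic acid 19,2α-lactone) | C=C1C[C@]23C[C@@]1(O)CC[C@H]2C1=C[C@@H]4[C@H](O)[C@@](C)(C(=O)O4)[C@H]1[C@@H]3C(=O)O | intermediate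
4 | tetrahydropyran-2-yl ester of 5 (3-O-THP ether and 7-THP ester, acetal carbons as epimer mixtures; not isolated) | C=C1C[C@]23C[C@@]1(O)CC[C@H]2C1=C[C@@H]4[C@H](OC5CCCCO5)[C@@](C)(C(=O)O4)[C@H]1[C@@H]3C(=O)OC6CCCCO6 | intermediate
5 | 13-hydroxy-3β-(tetrahydropyran-2-yloxy)-20-norgibberella-1(10),16-diene-7,19-dioic acid 19,2α-lactone (acetal carbon: both epimers) | C=C1C[C@]23C[C@@]1(O)CC[C@H]2C1=C[C@@H]4[C@H](OC5CCCCO5)[C@@](C)(C(=O)O4)[C@H]1[C@@H]3C(=O)O | intermediate
6 | 7-(methoxyoxalyl) mixed anhydride of 7 (not isolated) | C=C1C[C@]23C[C@@]1(OC(=O)C(=O)OC)CC[C@H]2C1=C[C@@H]4[C@H](OC5CCCCO5)[C@@](C)(C(=O)O4)[C@H]1[C@@H]3C(=O)OC(=O)C(=O)OC | intermediate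
7 | 13-(methoxyoxalyloxy)-3β-(tetrahydropyran-2-yloxy)-20-norgibberella-1(10),16-diene-7,19-dioic acid 19,2α-lactone | C=C1C[C@]23C[C@@]1(OC(=O)C(=O)OC)CC[C@H]2C1=C[C@@H]4[C@H](OC5CCCCO5)[C@@](C)(C(=O)O4)[C@H]1[C@@H]3C(=O)O | intermediate
8 | 3β-(tetrahydropyran-2-yloxy)-20-norgibberella-1(10),16-diene-7,19-dioic acid 19,2α-lactone (13-deoxy) | C=C1C[C@]23C[C@H]1CC[C@H]2C1=C[C@@H]4[C@H](OC5CCCCO5)[C@@](C)(C(=O)O4)[C@H]1[C@@H]3C(=O)O | intermediate
9 | tributyl(iodomethyl)stannane | CCCC[Sn](CCCC)(CCCC)CI | starting material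
10 | dipotassium 2α-hydroxy-3β-(tetrahydropyran-2-yloxy)-20-norgibberella-1(10),16-diene-7,19-dioate (not isolated) | C=C1C[C@]23C[C@H]1CC[C@H]2C1=C[C@@H](O)[C@H](OC4CCCCO4)[C@@](C)(C(=O)[O-])[C@H]1[C@@H]3C(=O)[O-].[K+].[K+] | intermediate
11 | 2α-[(tributylstannyl)methoxy]-3β-(tetrahydropyran-2-yloxy)-20-norgibberella-1(10),16-diene-7,19-dioic acid | C=C1C[C@]23C[C@H]1CC[C@H]2C1=C[C@@H](OC[Sn](CCCC)(CCCC)CCCC)[C@H](OC4CCCCO4)[C@@](C)(C(=O)O)[C@H]1[C@@H]3C(=O)O | intermediate
12 | dilithium 2α-(lithiomethoxy)-3β-(tetrahydropyran-2-yloxy)-20-norgibberella-1(10),16-diene-7,19-dioate (not isolated) | C=C1C[C@]23C[C@H]1CC[C@H]2C1=C[C@@H](OC[Li])[C@H](OC4CCCCO4)[C@@](C)(C(=O)O[Li])[C@H]1[C@@H]3C(=O)O[Li] | intermediate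
13 | trilithium salt of 20-hydroxy-3β-(tetrahydropyran-2-yloxy)gibberella-1,16-diene-7,19-dioic acid (10α-CH2OLi; not isolated) | C=C1C[C@]23C[C@H]1CC[C@H]2[C@]1(CO[Li])C=C[C@H](OC4CCCCO4)[C@@](C)(C(=O)O[Li])[C@H]1[C@@H]3C(=O)O[Li] | intermediate
14 | 3β-hydroxygibberella-1,16-diene-7,19-dioic acid 19,20-lactone | C=C1C[C@]23C[C@H]1CC[C@H]2[C@]12COC(=O)[C@](C)([C@@H](O)C=C1)[C@H]2[C@@H]3C(=O)O | intermediate
15 | 3-oxogibberella-1,16-diene-7,19-dioic acid 19,20-lactone | C=C1C[C@]23C[C@H]1CC[C@H]2[C@]12COC(=O)[C@](C)(C(=O)C=C1)[C@H]2[C@@H]3C(=O)O | intermediate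
16 | dipotassium 2-en-3-olate 7-carboxylate of 3-oxogibberell-16-ene-7,19-dioic acid 19,20-lactone (not isolated) | C=C1C[C@]23C[C@H]1CC[C@H]2[C@]12COC(=O)[C@](C)(C([O-])=CC1)[C@H]2[C@@H]3C(=O)[O-].[K+].[K+] | intermediate
17 | dipotassium salt (2-alkoxide, 7-carboxylate) of 2β-hydroxy-3-oxogibberell-16-ene-7,19-dioic acid 19,20-lactone (not isolated) | C=C1C[C@]23C[C@H]1CC[C@H]2[C@]12COC(=O)[C@](C)(C(=O)[C@@H]([O-])C1)[C@H]2[C@@H]3C(=O)[O-].[K+].[K+] | intermediate
18 | 2β,3β-dihydroxygibberell-16-ene-7,19-dioic acid 19,20-lactone (CNP0332607.1) | C=C1C[C@]23C[C@H]1CC[C@H]2[C@]12COC(=O)[C@](C)([C@@H](O)[C@@H](O)C1)[C@H]2[C@@H]3C(=O)O | target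

## Step count and risks

Total step count: 8. Longest linear sequence: 8 steps (1 → 18); steps 5 and 8 are one-flask sequences. The route is a design proposal and has not been run.

Steps most likely to fail, in order:

**Step 6 (key step).** A trianionic substrate must build a quaternary centre next to a carboxylate-bearing quaternary carbon. A [1,2]-shift, protonation of the carbanion, or butyl ketone formation at a carboxylate can compete. The fallback replaces the sigmatropic shift by a carbamate-directed syn-SN2′ substitution with a silylmethyl copper reagent, which is another reversed-polarity hydroxymethyl donor. It sets out from 10 and comes back at 14. Compound 10 is treated with PhNCO (1.1 equiv, THF/DMF, 0 °C, then cold aq. KHSO4) to give the 2α-(N-phenylcarbamoyloxy) diacid F1. F1 is deprotonated with MeLi (3 equiv, THF, −78 °C), complexed with CuI·2LiCl (1.1 equiv) and treated with (i-PrO)Me2SiCH2MgCl (3 equiv, −78 → 0 °C). The nitrogen-bound monovalent copper delivers the silylmethyl group to C10 on the face of the leaving carbamate (α), giving the 10α-(isopropoxydimethylsilyl)methyl 1-ene diacid F2. Tamao oxidation (KF, KHCO3, 30% H2O2, THF/MeOH, rt) gives the 20-hydroxy diacid F3, and the AcOH/THF/H2O treatment of step 6 lactonises it and removes THP to give 14.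

**Step 5.** The alkoxide must be alkylated in the presence of two carboxylates after a slow saponification of a hindered lactone. The fallback makes the same ether with the roles reversed, by palladium-catalysed allylic etherification. It sets out from 8 and comes back at 11. Pd(PPh3)4 (5 mol %, zerovalent palladium, THF, rt) ionises the allylic 19,2-lactone anti to the departing carboxylate. The zinc alkoxide made from Bu3SnCH2OH (2 equiv) and Et2Zn (2 equiv, one of which neutralises the C7 acid) attacks the π-allyl complex at the less hindered C2 on the face opposite to palladium (net retention, 2α). KHSO4 work-up gives 11 directly; no new compound is made (F0).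

**Step 8.** Three operations share one flask: 1,2-reduction may compete with 1,4-reduction, the borane-associated enolate may hydroxylate sluggishly, and the C3 selectivity cannot be checked on the way. The fallback separates the events and installs the C2 oxygen by Rubottom oxidation of an isolated silyl enol ether. It sets out from 15 and comes back at 18. Compound 15 is reduced with K[BH(s-Bu)3] (2.2 equiv, THF, −78 °C) and the enolate 16 is trapped with Me3SiCl/Et3N to give the bis(trimethylsilyl) compound (2-ene-3-silyl enol ether and silyl ester) F4. Dimethyldioxirane (1.05 equiv, acetone/CH2Cl2, −78 °C) oxidises the electron-rich enol ether from the β face in preference to the 16-ene, and aqueous citric acid gives the 2β-hydroxy-3-ketone acid F5. F5 is reduced in a separate step with K[BH(s-Bu)3] (3.2 equiv, THF, −78 °C) to 18.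

## Further compounds

F0 | step 5 | none | none
F1 | step 6 | 2α-(N-phenylcarbamoyloxy)-3β-(tetrahydropyran-2-yloxy)-20-norgibberella-1(10),16-diene-7,19-dioic acid | C=C1C[C@]23C[C@H]1CC[C@H]2C1=C[C@@H](OC(=O)Nc4ccccc4)[C@H](OC5CCCCO5)[C@@](C)(C(=O)O)[C@H]1[C@@H]3C(=O)O
F2 | step 6 | 20-(isopropoxydimethylsilyl)-3β-(tetrahydropyran-2-yloxy)gibberella-1,16-diene-7,19-dioic acid (10α-CH2Si) | C=C1C[C@]23C[C@H]1CC[C@H]2[C@]1(C[Si](C)(C)OC(C)C)C=C[C@H](OC4CCCCO4)[C@@](C)(C(=O)O)[C@H]1[C@@H]3C(=O)O
F3 | step 6 | 20-hydroxy-3β-(tetrahydropyran-2-yloxy)gibberella-1,16-diene-7,19-dioic acid | C=C1C[C@]23C[C@H]1CC[C@H]2[C@]1(CO)C=C[C@H](OC4CCCCO4)[C@@](C)(C(=O)O)[C@H]1[C@@H]3C(=O)O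
F4 | step 8 | trimethylsilyl 3-(trimethylsilyloxy)gibberella-2,16-diene-7,19-dioate 19,20-lactone | C=C1C[C@]23C[C@H]1CC[C@H]2[C@]12COC(=O)[C@](C)(C(O[Si](C)(C)C)=CC1)[C@H]2[C@@H]3C(=O)O[Si](C)(C)C
F5 | step 8 | 2β-hydroxy-3-oxogibberell-16-ene-7,19-dioic acid 19,20-lactone | C=C1C[C@]23C[C@H]1CC[C@H]2[C@]12COC(=O)[C@](C)(C(=O)[C@@H](O)C1)[C@H]2[C@@H]3C(=O)O
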